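The readings come from a simulation with made-up constants, noise included.

The leftover is what you read first. Alpha keeps 33% of its J at 1.33 min and beta 9% at 4.00 min. These fractions differ widely, yet multiplied by their charges they nearly coincide, at 0.0495 M and 0.0441 M. So I take the mean of these two readings as one level of J that a flask falls to whatever its charge, the equilibrium monomer concentration, 0.0468 M, and the fraction left is this level over the charge.

| flask | J | L | remark | time |
|---|---|---|---|---|
| alpha | 0.15 M | 1 mM | run made earlier |  |
| beta | 0.49 M | 1 mM | run made earlier |  |
| Wednesday's | 0.10 M | 1.0 mM |  | 10 min |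
| Thursday's | 0.40 M | 1.0 mM |  | 10 min |

| run | time / min | G / % | J / % |
|---|---|---|---|
| alpha | 0.500 | 70 | 31 |
| alpha | 1.33 | 66 | 33 |
| alpha | 3.00 | 69 | 34 |
| alpha | 8.00 | 63 | 32 |
| beta | 2.00 | 84 | 8 |
| beta | 4.00 | 86 | 9 |
| beta | 5.00 | 82 | 9 |
| beta | 8.00 | 81 | 9 |

(standard deviation of a reading: 2 percentage points)

- the average divides the monomer in chains by the number of chains begun, living and dead together
- the numbers in the tables scatter by 2 percentage points (one standard deviation)
- candidate steps: G -> Q; J + L -> Z + G; G + Z -> J + Z; J + Z -> G + Z
- the earlier runs do not show the number of chains; that part of a forecast is a guess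

- which of the two ends with the longer chains by the average number of monomer units in a chain (chains begun, living or dead) ("neither" if they lie within 10%) (Wednesday's / Thursday's / neither)
- average number of monomer units in a chain (chains begun, living or dead) at the end, Wednesday's
- average number of monomer units in a chain (chains begun, living or dead) at the end, Thursday's

Now draw the curve of the fraction of J left. It starts at one and falls steeply: alpha loses on average 1.38 min⁻¹ of its charge up to its first reading. I put the knee no later than beta's first reading, at 2.00 min. The level is then 46.8% for Wednesday's and 11.7% for Thursday's, and the rest of each charge stands as G. After the knee, G sinks slowly in the readings, by a fractional rate of 0.0101 min⁻¹, so 90.4% of it stays over 10 min. With one chain per L charged, which is a guess, I reckon lengths of 48.1 and 319.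

The forecast names Thursday's, with 48 and 320, on the ground "It is the same concentration, not the same J/G ratio". It uses the same readings as my reckoning, so the match is no check.

The flask gives Thursday's, at 44.7 for Wednesday's and 297 for Thursday's.

    G → Q (k = 2.90 × 10⁻⁴ s⁻¹)
    J + L → Z + G (k = 26.0 M⁻¹ s⁻¹)
    G + Z → J + Z, rate k3*[Z] as long as [G] is above zero (k = 7.50 s⁻¹)
    J + Z → G + Z, rate k4*[Z]*[J] (k = 160 M⁻¹ s⁻¹)

Thursday's chains are longer because of its charge of J, 0.40 M against 0.10 M: given Wednesday's charge of J, Thursday's length goes from 297 to 44.7. The forecast stands on its count of chains, and the neighbour of Wednesday's charged with 0.0017 M of L moves that count. Its J stays at 46.9%, where the level over the charge gives 46.8%. The reckoning with that charge gives a length of 28.3, and the flask stands at 26.3.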